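## Retrosynthetic overview

1. Target 25 comes from global O-debenzylation of the dibenzyl ether 24.
2. The tetralin carbocycle (the only ring in the target formed by the route) is closed last, by acid-mediated Friedel–Crafts cyclisation of the benzylic triol 21 (C1–C8a bond). The attacking 4-benzyloxy-3,5-dimethoxybenzyl ring is symmetric, so there is no regiochemical issue.
3. Triol 21 comes from LiAlH4 reduction of aldol adduct 20. The key C–C bond (C1–C2 of the tetralin) is made by intermolecular aldol addition of the lithium enolate of (R)-lactone 17 to O-benzylvanillin 18.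
4. Lactone 17 (a temporary ring, formed first and opened later) comes from Evans alkylation of acyl oxazolidinone 11 with tert-butyl bromoacetate, reductive auxiliary removal and lactonisation.
5. Imide 11 comes from syringaldehyde by benzylation, HWE olefination, conjugate reduction, saponification and N-acylation.

Assumption: O-benzylvanillin, trimethyl phosphonoacetate, (S)-4-benzyl-1,3-oxazolidin-2-one, tert-butyl bromoacetate and NaHMDS/LiHMDS solutions are bought.

## Route

Step 1
Reactants: 1 syringaldehyde (4-hydroxy-3,5-dimethoxybenzaldehyde); 2 benzyl bromide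
Product: 3 4-(benzyloxy)-3,5-dimethoxybenzaldehyde
Conditions: BnBr, K2CO3, DMF, 60 °C
Reagents that add atoms: benzyl bromide (2), BrCc1ccccc1
Why: Williamson ether synthesis (SN2 of the phenoxide on benzyl bromide) protects the phenol; the aldehyde is inert to carbonate.

Step 2
Reactants: 3 4-(benzyloxy)-3,5-dimethoxybenzaldehyde; 4 trimethyl phosphonoacetate
Product: 5 methyl (2E)-3-[4-(benzyloxy)-3,5-dimethoxyphenyl]prop-2-enoate
Conditions: (MeO)2P(O)CH2CO2Me, NaH, THF, 0 °C → rt
Reagents that add atoms: trimethyl phosphonoacetate (4), COC(=O)CP(=O)(OC)OC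
Why: Horner–Wadsworth–Emmons olefination of a non-enolisable aryl aldehyde with a stabilised phosphonate anion gives the (E)-cinnamate cleanly.

Step 3
Reactants: 5 methyl (2E)-3-[4-(benzyloxy)-3,5-dimethoxyphenyl]prop-2-enoate
Product: 6 methyl 3-[4-(benzyloxy)-3,5-dimethoxyphenyl]propanoate
Conditions: NaBH4 (3 equiv), NiCl2·6H2O (10 mol%), MeOH/THF, 0 °C
Reagents that add atoms: none
Why: Nickel boride conjugate reduction saturates the cinnamate C=C and leaves the ester and the aryl benzyl ether, which H2/Pd would cleave.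

Step 4
Reactants: 6 methyl 3-[4-(benzyloxy)-3,5-dimethoxyphenyl]propanoate
Product: 7 3-[4-(benzyloxy)-3,5-dimethoxyphenyl]propanoic acid
Conditions: LiOH·H2O, THF/MeOH/H2O, rt; then 1 M HCl
Reagents that add atoms: lithium hydroxide, [Li+].[OH-]
Why: Saponification of an unhindered methyl ester; nothing else in the molecule is base-labile.

Step 5
Reactants: 7 3-[4-(benzyloxy)-3,5-dimethoxyphenyl]propanoic acid; 8 pivaloyl chloride; 9 (4S)-4-benzyl-1,3-oxazolidin-2-one
Product: 11 (4S)-4-benzyl-3-{3-[4-(benzyloxy)-3,5-dimethoxyphenyl]propanoyl}-1,3-oxazolidin-2-one, via mixed pivalic anhydride 10 (not isolated)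
Conditions: PivCl, Et3N, THF, −20 °C; then LiCl, 9, −20 °C → rt
Reagents that add atoms: (4S)-4-benzyl-1,3-oxazolidin-2-one (9), O=C1N[C@@H](Cc2ccccc2)CO1; pivaloyl chloride (8), CC(C)(C)C(=O)Cl (its atoms remain only in 10)
Why: N-acylation through a mixed anhydride, where the LiCl/Et3N-activated oxazolidinone attacks the unhindered carbonyl and not the pivaloyl one.

Step 6
Reactants: 11 (4S)-4-benzyl-3-{3-[4-(benzyloxy)-3,5-dimethoxyphenyl]propanoyl}-1,3-oxazolidin-2-one; 12 tert-butyl bromoacetate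
Product: 14 tert-butyl (3R)-3-{[4-(benzyloxy)-3,5-dimethoxyphenyl]methyl}-4-[(4S)-4-benzyl-2-oxo-1,3-oxazolidin-3-yl]-4-oxobutanoate, via sodium Z-enolate 13 (not isolated)
Conditions: NaHMDS (1.1 equiv), THF, −78 °C; then BrCH2CO2t-Bu, −78 → −40 °C
Reagents that add atoms: tert-butyl bromoacetate (12), CC(C)(C)OC(=O)CBr
Why: Evans asymmetric alkylation, in which the chelated (Z)-enolate is alkylated on the face opposite the 4-benzyl group and so sets the new centre as R (C-3 of the target); the minor diastereomer is removed by chromatography.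

Step 7
Reactants: 14 tert-butyl (3R)-3-{[4-(benzyloxy)-3,5-dimethoxyphenyl]methyl}-4-[(4S)-4-benzyl-2-oxo-1,3-oxazolidin-3-yl]-4-oxobutanoate
Product: 15 tert-butyl (3R)-3-{[4-(benzyloxy)-3,5-dimethoxyphenyl]methyl}-4-hydroxybutanoate
Conditions: LiBH4 (2 equiv), THF, 0 °C → rt
Reagents that add atoms: none
Why: Reductive removal of the Evans auxiliary, since the activated exocyclic imide carbonyl is reduced by borohydride much faster than the tert-butyl ester and the stereocentre is not touched.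

Step 8
Reactants: 15 tert-butyl (3R)-3-{[4-(benzyloxy)-3,5-dimethoxyphenyl]methyl}-4-hydroxybutanoate
Product: 17 (4R)-4-{[4-(benzyloxy)-3,5-dimethoxyphenyl]methyl}oxolan-2-one, via hydroxy acid 16 (not isolated)
Conditions: TFA/CH2Cl2 (1:4), 0 °C → rt
Reagents that add atoms: none
Why: Acidolysis of the tert-butyl ester (loss of isobutene) is followed by spontaneous acid-catalysed lactonisation of the γ-hydroxy acid; the aryl benzyl ether survives TFA at rt.

Step 9
Reactants: 17 (4R)-4-{[4-(benzyloxy)-3,5-dimethoxyphenyl]methyl}oxolan-2-one; 18 4-(benzyloxy)-3-methoxybenzaldehyde (O-benzylvanillin)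
Product: 20 (3S,4R)-3-{[4-(benzyloxy)-3-methoxyphenyl](hydroxy)methyl}-4-{[4-(benzyloxy)-3,5-dimethoxyphenyl]methyl}oxolan-2-one (both carbinol epimers), via lithium enolate 19 (not isolated)
Conditions: LiHMDS (1.1 equiv), THF, −78 °C; then 18, −78 °C; AcOH quench at −78 °C
Reagents that add atoms: 4-(benzyloxy)-3-methoxybenzaldehyde (18), COc1cc(C=O)ccc1OCc1ccccc1
Why: Intermolecular aldol addition of the lactone enolate to a non-enolisable aldehyde on the face anti to the C-4 benzyl group gives the 3,4-trans lactone (C-2 of the target); the carbinol configuration is irrelevant because that centre is ionised in step 11.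

Step 10
Reactants: 20 (3S,4R)-3-{[4-(benzyloxy)-3-methoxyphenyl](hydroxy)methyl}-4-{[4-(benzyloxy)-3,5-dimethoxyphenyl]methyl}oxolan-2-one
Product: 21 (2R,3R)-2-{[4-(benzyloxy)-3-methoxyphenyl](hydroxy)methyl}-3-{[4-(benzyloxy)-3,5-dimethoxyphenyl]methyl}butane-1,4-diol (both carbinol epimers)
Conditions: LiAlH4, THF, 0 °C; Rochelle-salt work-up
Reagents that add atoms: none
Why: Hydride reduction of the lactone to the 1,4-diol, run cold so that reduction outruns retro-aldol, leaves both stereocentres and the benzyl ethers unchanged.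

Step 11
Reactants: 21 (2R,3R)-2-{[4-(benzyloxy)-3-methoxyphenyl](hydroxy)methyl}-3-{[4-(benzyloxy)-3,5-dimethoxyphenyl]methyl}butane-1,4-diol
Product: 24 [(1S,2R,3R)-7-(benzyloxy)-1-[4-(benzyloxy)-3-methoxyphenyl]-6,8-dimethoxy-1,2,3,4-tetrahydronaphthalene-2,3-diyl]dimethanol, via benzylic cation 22 (not isolated), via tetrahydrofuran ether 23 (not isolated)
Conditions: TFA (10 equiv), CH2Cl2 (0.02 M), 0 °C → rt; then aq. NaHCO3/MeOH
Reagents that add atoms: none
Why: Intramolecular Friedel–Crafts alkylation, in which acid ionises either carbinol epimer to the p-benzyloxybenzylic cation, the ether 23 formed by O-trapping re-ionises, and the doubly activated ring captures the cation irreversibly through a chair-like transition state with the aryl anti to the neighbouring CH2OH, setting C-1 as S (all-trans).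

Step 12
Reactants: 24 [(1S,2R,3R)-7-(benzyloxy)-1-[4-(benzyloxy)-3-methoxyphenyl]-6,8-dimethoxy-1,2,3,4-tetrahydronaphthalene-2,3-diyl]dimethanol
Product: 25 (+)-8-methoxyisolariciresinol
Conditions: H2 (1 atm), 10% Pd/C, MeOH/EtOAc, rt
Reagents that add atoms: none
Why: Catalytic hydrogenolysis removes both aryl benzyl ethers, and the C-1 diarylmethine C–H and the primary alcohols are stable under these mild conditions.

## Compound list

1 | syringaldehyde (4-hydroxy-3,5-dimethoxybenzaldehyde) | COc1cc(C=O)cc(OC)c1O | starting material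
2 | benzyl bromide | BrCc1ccccc1 | starting material
3 | 4-(benzyloxy)-3,5-dimethoxybenzaldehyde | COc1cc(C=O)cc(OC)c1OCc1ccccc1 | intermediate
4 | trimethyl phosphonoacetate | COC(=O)CP(=O)(OC)OC | starting material
5 | methyl (2E)-3-[4-(benzyloxy)-3,5-dimethoxyphenyl]prop-2-enoate | COC(=O)/C=C/c1cc(OC)c(OCc2ccccc2)c(OC)c1 | intermediate
6 | methyl 3-[4-(benzyloxy)-3,5-dimethoxyphenyl]propanoate | COC(=O)CCc1cc(OC)c(OCc2ccccc2)c(OC)c1 | intermediate
7 | 3-[4-(benzyloxy)-3,5-dimethoxyphenyl]propanoic acid | OC(=O)CCc1cc(OC)c(OCc2ccccc2)c(OC)c1 | intermediate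
8 | pivaloyl chloride | CC(C)(C)C(=O)Cl | starting material
9 | (4S)-4-benzyl-1,3-oxazolidin-2-one | O=C1N[C@@H](Cc2ccccc2)CO1 | starting material
10 | 3-[4-(benzyloxy)-3,5-dimethoxyphenyl]propanoic pivalic anhydride (not isolated) | CC(C)(C)C(=O)OC(=O)CCc1cc(OC)c(OCc2ccccc2)c(OC)c1 | intermediate
11 | (4S)-4-benzyl-3-{3-[4-(benzyloxy)-3,5-dimethoxyphenyl]propanoyl}-1,3-oxazolidin-2-one | COc1cc(CCC(=O)N2[C@@H](Cc3ccccc3)COC2=O)cc(OC)c1OCc1ccccc1 | intermediate
12 | tert-butyl bromoacetate | CC(C)(C)OC(=O)CBr | starting material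
13 | sodium (Z)-enolate of 11 (not isolated) | [Na+].[O-]/C(=C\Cc1cc(OC)c(OCc2ccccc2)c(OC)c1)N1[C@@H](Cc2ccccc2)COC1=O | intermediate
14 | tert-butyl (3R)-3-{[4-(benzyloxy)-3,5-dimethoxyphenyl]methyl}-4-[(4S)-4-benzyl-2-oxo-1,3-oxazolidin-3-yl]-4-oxobutanoate | CC(C)(C)OC(=O)C[C@@H](Cc1cc(OC)c(OCc2ccccc2)c(OC)c1)C(=O)N1[C@@H](Cc2ccccc2)COC1=O | intermediate
15 | tert-butyl (3R)-3-{[4-(benzyloxy)-3,5-dimethoxyphenyl]methyl}-4-hydroxybutanoate | CC(C)(C)OC(=O)C[C@@H](Cc1cc(OC)c(OCc2ccccc2)c(OC)c1)CO | intermediate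
16 | (3R)-3-{[4-(benzyloxy)-3,5-dimethoxyphenyl]methyl}-4-hydroxybutanoic acid (not isolated) | OC(=O)C[C@@H](Cc1cc(OC)c(OCc2ccccc2)c(OC)c1)CO | intermediate
17 | (4R)-4-{[4-(benzyloxy)-3,5-dimethoxyphenyl]methyl}oxolan-2-one | COc1cc(C[C@@H]2CC(=O)OC2)cc(OC)c1OCc1ccccc1 | intermediate
18 | 4-(benzyloxy)-3-methoxybenzaldehyde (O-benzylvanillin) | COc1cc(C=O)ccc1OCc1ccccc1 | starting material
19 | lithium enolate of 17, lithium (4R)-4-{[4-(benzyloxy)-3,5-dimethoxyphenyl]methyl}-4,5-dihydrofuran-2-olate (not isolated) | COc1cc(C[C@@H]2C=C([O-])OC2)cc(OC)c1OCc1ccccc1.[Li+] | intermediate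
20 | (3S,4R)-3-{[4-(benzyloxy)-3-methoxyphenyl](hydroxy)methyl}-4-{[4-(benzyloxy)-3,5-dimethoxyphenyl]methyl}oxolan-2-one, 3,4-trans, both carbinol epimers | COc1cc(C[C@@H](COC2=O)[C@H]2C(O)c2ccc(OCc3ccccc3)c(OC)c2)cc(OC)c1OCc1ccccc1 | intermediate
21 | (2R,3R)-2-{[4-(benzyloxy)-3-methoxyphenyl](hydroxy)methyl}-3-{[4-(benzyloxy)-3,5-dimethoxyphenyl]methyl}butane-1,4-diol, both carbinol epimers | COc1cc(C[C@@H](CO)[C@H](CO)C(O)c2ccc(OCc3ccccc3)c(OC)c2)cc(OC)c1OCc1ccccc1 | intermediate
22 | 4-benzyloxy-3-methoxybenzylic cation derived from 21 (not isolated) | COc1cc(C[C@@H](CO)[C@H](CO)[CH+]c2ccc(OCc3ccccc3)c(OC)c2)cc(OC)c1OCc1ccccc1 | intermediate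
23 | {(3R,4R)-2-[4-(benzyloxy)-3-methoxyphenyl]-4-{[4-(benzyloxy)-3,5-dimethoxyphenyl]methyl}oxolan-3-yl}methanol, C-2 epimers (not isolated) | COc1cc(C[C@@H](CO4)[C@H](CO)C4c2ccc(OCc3ccccc3)c(OC)c2)cc(OC)c1OCc1ccccc1 | intermediate
24 | [(1S,2R,3R)-7-(benzyloxy)-1-[4-(benzyloxy)-3-methoxyphenyl]-6,8-dimethoxy-1,2,3,4-tetrahydronaphthalene-2,3-diyl]dimethanol | COc1cc([C@H]2c3c(cc(OC)c(OCc4ccccc4)c3OC)C[C@@H](CO)[C@@H]2CO)ccc1OCc1ccccc1 | intermediate
25 | (+)-8-methoxyisolariciresinol, (6R,7R,8S)-8-(4-hydroxy-3-methoxyphenyl)-6,7-bis(hydroxymethyl)-1,3-dimethoxy-5,6,7,8-tetrahydronaphthalen-2-ol | COc1cc([C@H]2c3c(cc(OC)c(O)c3OC)C[C@@H](CO)[C@@H]2CO)ccc1O | target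

## Step count and risks

Total step count: 12. Longest linear sequence: 12 steps (1 → 25).

Three steps most likely to fail:

Step 11 (Friedel–Crafts closure of the free triol). The reaction may stall at the tetrahydrofuran ether 23, the primary alcohols may be trifluoroacetylated, and the peri-methoxy group may erode C-1 selectivity. The fallback sets out from 21. Peracetylation (Ac2O, pyridine, DMAP) gives (2R,3R)-2-{acetoxy[4-(benzyloxy)-3-methoxyphenyl]methyl}-3-{[4-(benzyloxy)-3,5-dimethoxyphenyl]methyl}butane-1,4-diyl diacetate F1. With the primary oxygens masked, ionisation of the benzylic acetate (BF3·OEt2, CH2Cl2, −40 → 0 °C) can only lead to C-cyclisation, giving [(1S,2R,3R)-7-(benzyloxy)-1-[4-(benzyloxy)-3-methoxyphenyl]-6,8-dimethoxy-1,2,3,4-tetrahydronaphthalene-2,3-diyl]bis(methylene) diacetate F2. Methanolysis (K2CO3, MeOH) comes back to the route at 24.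

Step 10 (LiAlH4 on a benzylic β-hydroxy lactone). The aluminium alkoxide can undergo retro-aldol before the lactone is reduced. The fallback sets out from 20 and reverses the order of ring closure and reduction. TFA/CH2Cl2 cyclises 20 directly to (3aR,9S,9aR)-7-(benzyloxy)-9-[4-(benzyloxy)-3-methoxyphenyl]-6,8-dimethoxy-3a,4,9,9a-tetrahydronaphtho[2,3-c]furan-1(3H)-one F3, which has no β-hydroxy carbonyl unit. LiAlH4 then reduces it and the route is rejoined at 24. It is the second choice because the rigid trans-fused lactone cannot relieve the peri strain between the C-9 aryl and the 8-OMe, so the C-9 configuration must be confirmed (J and NOE) before going on.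

Step 7 (hydride removal of the auxiliary next to a tert-butyl ester). Hydride may attack the ring carbonyl of the α-branched imide, giving a ring-opened hydroxy amide, or the reduction may be sluggish. The fallback sets out from 14. LiOH/H2O2 (THF/H2O, 0 °C) hydrolyses the imide to (2R)-2-{[4-(benzyloxy)-3,5-dimethoxyphenyl]methyl}-4-tert-butoxy-4-oxobutanoic acid F4, with recovery of 9. BH3·SMe2 (THF, 0 °C → rt) then reduces the free acid chemoselectively in the presence of the tert-butyl ester, and the route is rejoined at 15.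

## Further compounds

F1 | step 11 | (2R,3R)-2-{acetoxy[4-(benzyloxy)-3-methoxyphenyl]methyl}-3-{[4-(benzyloxy)-3,5-dimethoxyphenyl]methyl}butane-1,4-diyl diacetate | COc1cc(C[C@@H](COC(C)=O)[C@H](COC(C)=O)C(OC(C)=O)c2ccc(OCc3ccccc3)c(OC)c2)cc(OC)c1OCc1ccccc1
F2 | step 11 | [(1S,2R,3R)-7-(benzyloxy)-1-[4-(benzyloxy)-3-methoxyphenyl]-6,8-dimethoxy-1,2,3,4-tetrahydronaphthalene-2,3-diyl]bis(methylene) diacetate | COc1cc([C@H]2c3c(cc(OC)c(OCc4ccccc4)c3OC)C[C@@H](COC(C)=O)[C@@H]2COC(C)=O)ccc1OCc1ccccc1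
F3 | step 10 | (3aR,9S,9aR)-7-(benzyloxy)-9-[4-(benzyloxy)-3-methoxyphenyl]-6,8-dimethoxy-3a,4,9,9a-tetrahydronaphtho[2,3-c]furan-1(3H)-one | COc1cc([C@H]2c3c(cc(OC)c(OCc4ccccc4)c3OC)C[C@@H](COC5=O)[C@@H]25)ccc1OCc1ccccc1
F4 | step 7 | (2R)-2-{[4-(benzyloxy)-3,5-dimethoxyphenyl]methyl}-4-tert-butoxy-4-oxobutanoic acid | CC(C)(C)OC(=O)C[C@@H](Cc1cc(OC)c(OCc2ccccc2)c(OC)c1)C(O)=O
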